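**Retrosynthetic overview**
1. Ring A, the quinone and the only ring of the target, is unmasked last from its O-MOM/O-methyl hydroquinone diether with (NH4)2Ce(NO3)6. The tiglate is attached one step earlier by Steglich esterification of the free (S)-allylic alcohol.
2. The key disconnection is the bond between chain C2 (the alkene carbon that carries ring A) and chain C3 (the carbinol carbon). It is made by lithiation–borylation: a 1-arylvinyl pinacol boronic ester reacts with the (+)-sparteine-lithiated homoprenyl 2,4,6-triisopropylbenzoate, a 1,2-metallate shift follows, and the C–B bond is oxidised in the same flask.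
3. Enabling feature: the O-bearing carbon C3 sits directly on the sp2 carbon C2 of the exocyclic C=CH2 group on ring A. The C3–O bond is therefore a masked allylic C–B bond, the migrating group is an sp2 carbon, and C3 is the prochiral OCH2 of achiral 4-methylpent-3-en-1-ol.
4. Ring order: no carbocycle is formed. Ring A is bought as an arene, its oxygen pattern is completed by Baeyer–Villiger oxidation, and the chain anchor is placed by MOM-directed ortho-lithiation. The dioxaborolane is a temporary ring, introduced in step 5 and lost in step 7.

Key step: step 7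

Assumption: 2,4-dimethoxy-3-methylbenzaldehyde, 4-methylpent-3-en-1-ol, tiglic acid, 2,4,6-triisopropylbenzoyl chloride and (+)-sparteine are taken as commercially available; chain locants follow the hepta-1,5-diene name.

Step 1
Reactants: 1 2,4-dimethoxy-3-methylbenzaldehyde
Product: 3 2,4-dimethoxy-3-methylphenol, via aryl formate 2 (not isolated)
Conditions: mCPBA, CH2Cl2, 0 °C to rt; then K2CO3 (cat.), MeOH, rt
Reagents that add atoms: mCPBA, O=C(OO)c1cccc(Cl)c1
Why: In this Baeyer–Villiger oxidation the electron-rich 2,4-dimethoxyaryl group should migrate in preference to hydrogen, and base-catalysed methanolysis of formate 2 frees the phenol oxygen that later becomes the quinone oxygen next to the side chain.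

Step 2
Reactants: 3 2,4-dimethoxy-3-methylphenol
Product: 4 1,3-dimethoxy-4-(methoxymethoxy)-2-methylbenzene
Conditions: MOMCl, i-Pr2NEt, CH2Cl2, 0 °C to rt
Reagents that add atoms: chloromethyl methyl ether (MOMCl), COCCl
Why: O-alkylation of the phenol (MOM acetal protection) gives a base-stable ether that is also the strongest ortho-directing group on the ring.

Step 3
Reactants: 4 1,3-dimethoxy-4-(methoxymethoxy)-2-methylbenzene
Product: 6 1-[3,5-dimethoxy-2-(methoxymethoxy)-4-methylphenyl]ethan-1-one, via aryllithium 5 (not isolated)
Conditions: n-BuLi, THF, 0 °C; then MeC(O)N(OMe)Me, −78 °C to rt; then H2O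
Reagents that add atoms: N-methoxy-N-methylacetamide, CC(=O)N(C)OC
Why: In this directed ortho-metalation the bidentate OCH2OCH3 group should outcompete the single methoxy groups and place lithium on the free carbon beside it, and acylation with the N-methoxy-N-methylamide stops at the ketone because the chelated tetrahedral adduct survives until the quench.

Step 4
Reactants: 6 1-[3,5-dimethoxy-2-(methoxymethoxy)-4-methylphenyl]ethan-1-one
Product: 8 1-[3,5-dimethoxy-2-(methoxymethoxy)-4-methylphenyl]ethenyl trifluoromethanesulfonate, via potassium enolate 7 (not isolated)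
Conditions: KN(SiMe3)2, THF, −78 °C; then PhNTf2, −78 to 0 °C
Reagents that add atoms: N-phenylbis(trifluoromethanesulfonimide), O=S(=O)(N(c1ccccc1)S(=O)(=O)C(F)(F)F)C(F)(F)F
Why: This is a standard enol triflate synthesis in which the methyl ketone has a single enolisable site and O-sulfonylation of its enolate fixes the future C=CH2 group.

Step 5
Reactants: 8 1-[3,5-dimethoxy-2-(methoxymethoxy)-4-methylphenyl]ethenyl trifluoromethanesulfonate
Product: 9 2-{1-[3,5-dimethoxy-2-(methoxymethoxy)-4-methylphenyl]ethenyl}-4,4,5,5-tetramethyl-1,3,2-dioxaborolane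
Conditions: B2pin2, PdCl2(PPh3)2 (cat.), PPh3 (cat.), KOPh, toluene, 50 °C
Reagents that add atoms: bis(pinacolato)diboron, CC1(C)OB(OC1(C)C)B1OC(C)(C)C(C)(C)O1
Why: This Miyaura borylation of an alkenyl triflate proceeds by oxidative addition to zerovalent palladium, phenoxide-assisted transmetalation with B2pin2 and reductive elimination, and the weak base KOPh suppresses Suzuki-type homocoupling.

Step 6
Reactants: 10 4-methylpent-3-en-1-ol
Product: 11 4-methylpent-3-en-1-yl 2,4,6-triisopropylbenzoate
Conditions: 2,4,6-triisopropylbenzoyl chloride, Et3N, DMAP (cat.), CH2Cl2, reflux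
Reagents that add atoms: 2,4,6-triisopropylbenzoyl chloride, CC(C)c1cc(C(C)C)c(C(=O)Cl)c(C(C)C)c1
Why: DMAP-catalysed acylation of the unhindered primary alcohol gives a benzoate whose carbonyl is shielded from attack by s-BuLi yet still directs α-lithiation and later serves as a good leaving group.

Step 7
Reactants: 11 4-methylpent-3-en-1-yl 2,4,6-triisopropylbenzoate; 9 2-{1-[3,5-dimethoxy-2-(methoxymethoxy)-4-methylphenyl]ethenyl}-4,4,5,5-tetramethyl-1,3,2-dioxaborolane
Product: 15 (3S)-2-[3,5-dimethoxy-2-(methoxymethoxy)-4-methylphenyl]-6-methylhepta-1,5-dien-3-ol, via lithiated benzoate 12 (not isolated), via boronate complex 13 (not isolated), via allylic boronic ester 14 (not isolated)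
Conditions: 11, s-BuLi, (+)-sparteine, Et2O, −78 °C, 5 h; add 9 in Et2O, −78 °C, 2 h; then reflux, 16 h; then NaOH aq, H2O2, THF, 0 °C to rt
Reagents that add atoms: hydrogen peroxide, OO
Why: s-BuLi·(+)-sparteine, held by the benzoate carbonyl, should remove the pro-R hydrogen of the OCH2 group of 11 to give the configurationally stable (R)-α-oxy-organolithium 12, which adds to the vacant orbital on boron of 9 with retention to give boronate complex 13. On warming, the sp2 carbon that carries the arene migrates from boron to the carbinol carbon antiperiplanar to the departing triisopropylbenzoate, so the C(sp2)–C(sp3) bond forms with inversion to give (S)-14, and NaOH/H2O2 then replaces boron by oxygen with retention to give (S)-15. The closest known reaction type is the lithiation–borylation of primary hindered benzoates and carbamates with alkenyl pinacol boronic esters (a stereospecific 1,2-metallate rearrangement of the Matteson type), followed by oxidation to the allylic alcohol. No ring is closed, and the dioxaborolane ring brought in with 9 is lost in the oxidation. The single new stereocentre is set by the chiral diamine alone (reagent control on two achiral partners) and is relayed through three stereospecific events: retention, inversion, retention. The step needs α- over allylic deprotonation (secured by the proximity effect of the benzoate C=O), carbon over oxygen migration (secured by the high migratory aptitude of the alkenyl group and the good leaving group), and no 1,3-shift of boron before oxidation (secured by the pinacol ester).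

Step 8
Reactants: 15 (3S)-2-[3,5-dimethoxy-2-(methoxymethoxy)-4-methylphenyl]-6-methylhepta-1,5-dien-3-ol; 16 tiglic acid, (E)-2-methylbut-2-enoic acid
Product: 17 (3S)-2-[3,5-dimethoxy-2-(methoxymethoxy)-4-methylphenyl]-6-methylhepta-1,5-dien-3-yl (E)-2-methylbut-2-enoate
Conditions: DCC, DMAP (cat.), CH2Cl2, 0 °C to rt
Reagents that add atoms: none
Why: Steglich esterification acylates the oxygen only, so the C3–O bond and the (S) centre stay untouched, and the thermodynamically preferred (E) geometry of the tigloyl group should be kept under these mild conditions.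

Step 9
Reactants: 17 (3S)-2-[3,5-dimethoxy-2-(methoxymethoxy)-4-methylphenyl]-6-methylhepta-1,5-dien-3-yl (E)-2-methylbut-2-enoate
Product: 18 (3S)-2-(5-methoxy-4-methyl-3,6-dioxocyclohexa-1,4-dien-1-yl)-6-methylhepta-1,5-dien-3-yl (E)-2-methylbut-2-enoate (target)
Conditions: (NH4)2Ce(NO3)6, MeCN/H2O, 0 °C, short contact time
Reagents that add atoms: water, O
Why: In this oxidative dealkylation of a hydroquinone diether, two one-electron oxidations by tetravalent cerium and ipso attack of water at the two para-related O-bearing ring carbons expel methanol and the MOM residue, the para-quinone should be favoured over the ortho-quinone, and the short contact at 0 °C should spare the alkenes, the ester and the stereocentre.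

**Compound list**
1 | 2,4-dimethoxy-3-methylbenzaldehyde | COc1ccc(C=O)c(OC)c1C | starting material
2 | 2,4-dimethoxy-3-methylphenyl formate | COc1ccc(OC=O)c(OC)c1C | intermediate
3 | 2,4-dimethoxy-3-methylphenol | COc1ccc(O)c(OC)c1C | intermediate
4 | 1,3-dimethoxy-4-(methoxymethoxy)-2-methylbenzene | COCOc1ccc(OC)c(C)c1OC | intermediate
5 | [3,5-dimethoxy-2-(methoxymethoxy)-4-methylphenyl]lithium | [Li]c1cc(OC)c(C)c(OC)c1OCOC | intermediate
6 | 1-[3,5-dimethoxy-2-(methoxymethoxy)-4-methylphenyl]ethan-1-one | CC(=O)c1cc(OC)c(C)c(OC)c1OCOC | intermediate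
7 | potassium 1-[3,5-dimethoxy-2-(methoxymethoxy)-4-methylphenyl]ethen-1-olate | C=C([O-])c1cc(OC)c(C)c(OC)c1OCOC.[K+] | intermediate
8 | 1-[3,5-dimethoxy-2-(methoxymethoxy)-4-methylphenyl]ethenyl trifluoromethanesulfonate | C=C(OS(=O)(=O)C(F)(F)F)c1cc(OC)c(C)c(OC)c1OCOC | intermediate
9 | 2-{1-[3,5-dimethoxy-2-(methoxymethoxy)-4-methylphenyl]ethenyl}-4,4,5,5-tetramethyl-1,3,2-dioxaborolane | C=C(B1OC(C)(C)C(C)(C)O1)c1cc(OC)c(C)c(OC)c1OCOC | intermediate
10 | 4-methylpent-3-en-1-ol | CC(C)=CCCO | starting material
11 | 4-methylpent-3-en-1-yl 2,4,6-triisopropylbenzoate | CC(C)c1cc(C(C)C)c(C(=O)OCCC=C(C)C)c(C(C)C)c1 | intermediate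
12 | (1R)-1-lithio-4-methylpent-3-en-1-yl 2,4,6-triisopropylbenzoate (sparteine-bound) | CC(C)c1cc(C(C)C)c(C(=O)O[C@@H](CC=C(C)C)[Li])c(C(C)C)c1 | intermediate
13 | lithium boronate complex formed from 12 and 9, (R) at the O-bearing carbon | CC(C)c1cc(C(C)C)c(C(=O)O[C@@H](CC=C(C)C)[B-]2(C(=C)c3cc(OC)c(C)c(OC)c3OCOC)OC(C)(C)C(C)(C)O2)c(C(C)C)c1.[Li+] | intermediate
14 | 2-{(3S)-2-[3,5-dimethoxy-2-(methoxymethoxy)-4-methylphenyl]-6-methylhepta-1,5-dien-3-yl}-4,4,5,5-tetramethyl-1,3,2-dioxaborolane | C=C(c1cc(OC)c(C)c(OC)c1OCOC)[C@H](CC=C(C)C)B1OC(C)(C)C(C)(C)O1 | intermediate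
15 | (3S)-2-[3,5-dimethoxy-2-(methoxymethoxy)-4-methylphenyl]-6-methylhepta-1,5-dien-3-ol | C=C(c1cc(OC)c(C)c(OC)c1OCOC)[C@H](CC=C(C)C)O | intermediate
16 | tiglic acid, (E)-2-methylbut-2-enoic acid | C/C=C(\C)C(=O)O | starting material
17 | (3S)-2-[3,5-dimethoxy-2-(methoxymethoxy)-4-methylphenyl]-6-methylhepta-1,5-dien-3-yl (E)-2-methylbut-2-enoate | C=C(c1cc(OC)c(C)c(OC)c1OCOC)[C@H](CC=C(C)C)OC(=O)/C(C)=C/C | intermediate
18 | (3S)-2-(5-methoxy-4-methyl-3,6-dioxocyclohexa-1,4-dien-1-yl)-6-methylhepta-1,5-dien-3-yl (E)-2-methylbut-2-enoate | C=C(C1=CC(=O)C(C)=C(OC)C1=O)[C@H](CC=C(C)C)OC(=O)/C(C)=C/C | target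

Total step count: 9
Longest linear sequence: 8 steps (steps 1–5, 7, 8 and 9; step 6 is the side branch)

**Steps most likely to fail**

1. Step 7.
What may go wrong: allylic deprotonation of 11 may compete with α-deprotonation. The organolithium may be captured slowly or reversibly at the hindered α-arylvinyl boron, with erosion of configurational purity. Migration may also be incomplete before the oxidation.
Fallback (sets out from 8 and 10, comes back at 15): alcohol 10 is oxidised with Dess–Martin periodinane to 4-methylpent-3-enal F1, which is used at once because it slips easily into conjugation. A catalytic asymmetric Nozaki–Hiyama–Kishi coupling of triflate 8 with F1 follows (CrCl2 cat., NiCl2 cat., chiral oxazoline–sulfonamide ligand, Mn, Cp2ZrCl2, MeCN). It should add the alkenylchromium species to the Re face of the aldehyde and give 15 directly, forming the same bond by carbonyl addition instead of a boron-to-carbon shift.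

2. Step 9.
What may go wrong: the electron-rich styrene-type or prenyl alkene may be oxidised by radical-cation pathways, the allylic ester may solvolyse in the acidic medium, or oxidation may go towards the ortho-quinone.
Fallback (sets out from 17, comes back at 18): the MOM group is removed first under nearly neutral conditions (Me3SiOTf, 2,2'-bipyridyl, CH2Cl2, 0 °C; then H2O). This gives the free 4-methoxyphenol, (3S)-2-(2-hydroxy-3,5-dimethoxy-4-methylphenyl)-6-methylhepta-1,5-dien-3-yl (E)-2-methylbut-2-enoate F2. F2 is then oxidised in a two-electron process with PhI(OAc)2 in MeCN/H2O at 0 °C. Water attacks the para carbon and methanol leaves, which should give 18 without any one-electron metal oxidant.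

3. Step 4.
What may go wrong: the electron-rich 1-arylvinyl triflate may ionise or hydrolyse during isolation, or the enolate may be sulfonylated incompletely.
Fallback (sets out from 6, comes back at 9): ketone 6 is condensed with 2,4,6-triisopropylbenzenesulfonyl hydrazide in THF to give the (E)-trisylhydrazone F3. A Shapiro reaction (n-BuLi, 2.2 equiv, THF, −78 to 0 °C) expels nitrogen and sulfinate to give the 1-arylvinyllithium F4. F4 is trapped at −78 °C with 2-isopropoxy-4,4,5,5-tetramethyl-1,3,2-dioxaborolane to return at boronate 9, so that neither triflate 8 nor the palladium step is needed.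

**Further compounds**
F1 | step 7 | 4-methylpent-3-enal | CC(C)=CCC=O
F2 | step 9 | (3S)-2-(2-hydroxy-3,5-dimethoxy-4-methylphenyl)-6-methylhepta-1,5-dien-3-yl (E)-2-methylbut-2-enoate | C=C(c1cc(OC)c(C)c(OC)c1O)[C@H](CC=C(C)C)OC(=O)/C(C)=C/C
F3 | step 4 | (E)-N'-{1-[3,5-dimethoxy-2-(methoxymethoxy)-4-methylphenyl]ethylidene}-2,4,6-triisopropylbenzenesulfonohydrazide | C/C(c1cc(OC)c(C)c(OC)c1OCOC)=N\NS(=O)(=O)c1c(C(C)C)cc(C(C)C)cc1C(C)C
F4 | step 4 | {1-[3,5-dimethoxy-2-(methoxymethoxy)-4-methylphenyl]ethenyl}lithium | [Li]C(=C)c1cc(OC)c(C)c(OC)c1OCOC
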